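# Gericudranin E: proposed total synthesis

**Assumptions.** The target SMILES is (2R,3R)-6-(4-hydroxybenzyl)dihydrokaempferol, a 2,3-trans 5,7,4'-trihydroxy-dihydroflavonol. Only substrates, intermediates and the target are numbered; reagents, catalysts and solvents are named in the steps. I assume the (S)-BINOL/La/Ph3P=O system delivers the (αR,βS)-chalcone oxide. If the opposite enantiomer forms, (R)-BINOL is used.

## Retrosynthesis

1. The target comes from global hydrogenolytic debenzylation of the tetra-O-benzyl (2R,3R)-dihydroflavonol **10**.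
2. The pyranone C ring is closed last. A new stereoinvertive 6-endo opening of a trans-α,β-epoxy ketone by the ortho phenol forms the O1–C2 bond. Cβ is inverted to give C2 (R), and Cα is retained as C3 (R).
3. Both epoxide stereocentres come from catalytic asymmetric Weitz–Scheffer epoxidation of a chalcone. The chalcone comes from Claisen–Schmidt condensation of a hindered acetophenone.
4. The acetophenone is built from phloroacetophenone. The ring oxygen is masked as a bulky TIPS ether, which sterically steers Friedel–Crafts benzylation to C5' (C6 of the flavonoid) rather than C3' (C8).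
5. Rings form in the order: A ring (pre-existing) → benzyl substituent → enone → epoxide → C ring.

## Route

**Step 1**
Reactants: **1** 2,4,6-trihydroxyacetophenone (phloroacetophenone)
Product: **2** 1-[4,6-bis(benzyloxy)-2-hydroxyphenyl]ethanone
Conditions: BnBr (2.1 equiv), K2CO3, acetone, reflux
Reagents that add atoms: benzyl bromide, BrCc1ccccc1
Why: Williamson etherification. The acidic 4-OH reacts first, then one ortho OH. The last OH is H-bonded to the ketone and resists alkylation. The 2'/6' OHs are equivalent at this stage, so there is no regiochemical issue.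

**Step 2**
Reactants: **2**
Product: **3** 1-[4,6-bis(benzyloxy)-2-(triisopropylsilyloxy)phenyl]ethanone
Conditions: TIPSCl (1.5 equiv), imidazole, DMAP (cat.), DMF, 60 °C
Reagents that add atoms: triisopropylsilyl chloride, CC(C)[Si](Cl)(C(C)C)C(C)C
Why: Silylation of the chelated phenol. It masks the future ring oxygen (O1) and places a very bulky group next to C3'.

**Step 3**
Reactants: **3**; **4** 4-(benzyloxy)benzyl alcohol
Product: **5** 1-[4,6-bis(benzyloxy)-5-(4-benzyloxybenzyl)-2-(triisopropylsilyloxy)phenyl]ethanone
Conditions: Sc(OTf)3 (5 mol %), MeNO2, 25 °C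
Reagents that add atoms: none (**4** is the numbered reactant; water is lost)
Why: Friedel–Crafts benzylation through the p-alkoxybenzyl cation, which is reversible on this electron-rich arene. C3' is shielded by the forced-inward OTIPS group, while C5' is flanked only by OBn groups. The benzyl group therefore ends up at the future C6, para to O1.

**Step 4**
Reactants: **5**; **6** 4-(benzyloxy)benzaldehyde
Product: **7** (E)-chalcone, 1-aryl-3-(4-benzyloxyphenyl)prop-2-en-1-one
Conditions: KOH, EtOH/THF, rt, 48 h
Reagents that add atoms: none (**6** is the numbered reactant; water is lost)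
Why: Claisen–Schmidt condensation. It is standard for 2,4,6-trioxygenated acetophenones, and the aryl TIPS ether survives mild hydroxide at rt.

**Step 5**
Reactants: **7**
Product: **8** (αR,βS)-trans-chalcone oxide, 2'-OTIPS
Conditions: La(OiPr)3 (10 mol %), (S)-BINOL (10 mol %), Ph3P=O (30 mol %), cumene hydroperoxide (1.5 equiv), 4 Å MS, THF, rt
Reagents that add atoms: cumene hydroperoxide (supplies the epoxide O), CC(C)(OO)c1ccccc1
Why: Shibasaki-type catalytic asymmetric Weitz–Scheffer epoxidation through a chiral lanthanoid hydroperoxide (conjugate addition, then ring closure). This sets both epoxide stereocentres, trans, (αR,βS), which become C3 (R) and, after inversion, C2 (R).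

**Step 6**
Reactants: **8**
Product: **9** (αR,βS)-chalcone oxide with free 2'-OH
Conditions: TBAF/AcOH (1:1), THF, 0 °C, 30 min
Reagents that add atoms: none
Why: Fluoride desilylation. Buffering with AcOH avoids a phenoxide-triggered base-mediated 5-exo closure (aurone pathway). The epoxide and benzyl ethers are untouched and no stereocentre is affected.

**Step 7**
Reactants: **9**
Product: **10** (2R,3R)-5,7,4'-tris(benzyloxy)-6-(4-benzyloxybenzyl)-3-hydroxyflavanone
Conditions: HFIP/CH2Cl2 (1:1), 0.02 M, 25 °C, 12 h
Reagents that add atoms: none (an isomerisation)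
Why: Proposed new method: HFIP is a strong H-bond donor that is ionising but non-nucleophilic. It activates the epoxide oxygen, so the benzylic Cβ–O bond (stabilised by the p-benzyloxyphenyl group) is the weak bond, while the α-keto Cα–O bond is disfavoured toward positive charge. This reverses the 5-exo (Cα) preference of base-mediated opening of 2'-hydroxychalcone epoxides. The tethered phenol then attacks Cβ anti to the epoxide C–O bond in a loose SN2-type 6-endo-tet closure. Cβ is inverted (βS → C2 R) and Cα is retained (αR → C3 R), giving the 2,3-trans product. The closest known chemistry is acid-promoted endo-selective epoxy-alcohol cyclisation, HFIP-promoted benzylic epoxide opening, and Algar–Flynn–Oyamada-type formation of trans-dihydroflavonols.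

**Step 8**
Reactants: **10**
Product: **11** Gericudranin E, (2R,3R)-3,5,7-trihydroxy-6-(4-hydroxybenzyl)-2-(4-hydroxyphenyl)chroman-4-one
Conditions: H2 (1 atm), 10% Pd/C, EtOAc/MeOH (1:1), rt, 2 h
Reagents that add atoms: none (H2 only adds hydrogen)
Why: Hydrogenolysis of four aryl benzyl ethers. The C2 and C3 stereocentres are not touched, and the short reaction time at 1 atm avoids benzylic C2–O cleavage and ketone reduction.

## Compound list

| No. | Name | SMILES | Role |
|---|---|---|---|
| 1 | 2,4,6-Trihydroxyacetophenone | CC(=O)c1c(O)cc(O)cc1O | starting material |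
| 2 | 1-[4,6-Bis(benzyloxy)-2-hydroxyphenyl]ethanone | CC(=O)c1c(O)cc(OCc2ccccc2)cc1OCc1ccccc1 | intermediate |
| 3 | 2'-OTIPS-4',6'-bis(benzyloxy)acetophenone | CC(=O)c1c(O[Si](C(C)C)(C(C)C)C(C)C)cc(OCc2ccccc2)cc1OCc1ccccc1 | intermediate |
| 4 | 4-(Benzyloxy)benzyl alcohol | OCc1ccc(OCc2ccccc2)cc1 | starting material |
| 5 | 5'-(4-Benzyloxybenzyl)-2'-OTIPS-4',6'-bis(benzyloxy)acetophenone | CC(=O)c1c(O[Si](C(C)C)(C(C)C)C(C)C)cc(OCc2ccccc2)c(Cc2ccc(OCc3ccccc3)cc2)c1OCc1ccccc1 | intermediate |
| 6 | 4-(Benzyloxy)benzaldehyde | O=Cc1ccc(OCc2ccccc2)cc1 | starting material |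
| 7 | (E)-Chalcone from 5 and 6 | O=C(/C=C/c1ccc(OCc2ccccc2)cc1)c1c(O[Si](C(C)C)(C(C)C)C(C)C)cc(OCc2ccccc2)c(Cc2ccc(OCc3ccccc3)cc2)c1OCc1ccccc1 | intermediate |
| 8 | (αR,βS)-trans-Chalcone oxide, 2'-OTIPS | O=C(c1c(O[Si](C(C)C)(C(C)C)C(C)C)cc(OCc2ccccc2)c(Cc2ccc(OCc3ccccc3)cc2)c1OCc1ccccc1)[C@@H]1O[C@H]1c1ccc(OCc2ccccc2)cc1 | intermediate |
| 9 | (αR,βS)-trans-Chalcone oxide, free 2'-OH | O=C(c1c(O)cc(OCc2ccccc2)c(Cc2ccc(OCc3ccccc3)cc2)c1OCc1ccccc1)[C@@H]1O[C@H]1c1ccc(OCc2ccccc2)cc1 | intermediate |
| 10 | (2R,3R)-Tetra-O-benzyl-6-benzyl-dihydroflavonol | O=C1c2c(OCc3ccccc3)c(Cc3ccc(OCc4ccccc4)cc3)c(OCc3ccccc3)cc2O[C@H](c2ccc(OCc3ccccc3)cc2)[C@H]1O | intermediate |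
| 11 | Gericudranin E | O=C1c2c(cc(O)c(Cc3ccc(O)cc3)c2O)O[C@H](c2ccc(O)cc2)[C@H]1O | target |

## Totals

- Total steps: 8
- Longest linear sequence: 8 steps (from **1**)

## Three steps most likely to fail

1. **Step 7 (proposed new cyclisation).** Risks are SN1-type stereoerosion, Meinwald acyl shift, or residual 5-exo closure.
   Fallback (known chemistry, different approach): skip the epoxide. Take the chalcone from Step 4, remove TIPS, and cyclise to the flavanone with NaOAc in EtOH. Then form the silyl enol ether (LiHMDS, TMSCl) and oxidise with DMDO (Rubottom-type), which gives the trans-3-hydroxyflavanone. Resolve racemic **10** by preparative chiral HPLC, then run Step 8.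
2. **Step 5 (asymmetric epoxidation).** The 2,6-dioxygenated aryl enone is hindered, so ee or conversion may be poor.
   Fallback: racemic Weitz–Scheffer epoxidation (H2O2, NaOH, THF/MeOH) of **7**, followed by preparative chiral-phase HPLC resolution of epoxide **8**. This replaces catalytic asymmetric induction with resolution.
3. **Step 3 (C5' vs C3' benzylation).** The selectivity rests on the steric difference between OTIPS and OBn, and the Lewis acid might cleave a benzyl or silyl ether.
   Fallback: fix regiochemistry stepwise. Brominate **3** with NBS in MeCN, separate any C3'-bromo isomer, and run Negishi coupling of the 5'-bromide with 4-(benzyloxy)benzylzinc bromide (Pd-PEPPSI-IPr) to give **5**.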